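**Strategy.** The target is a C2-symmetric oxolane in which C3 and C4 are both α-carbons of aryl ketones and stand 1,5 to each other through the ring oxygen (C3–C2–O1–C5–C4). The plan cuts C3–C4, the bond that an α,α'-coupling of two chalcone units would make in nature. The precursor is the acyclic (S,S)-bis(β-keto) ether 15, assembled by iridium-catalysed allylic etherification. Oxidation of its double enolate with CuCl2 joins the two α-carbons, which closes the oxolane and creates the 1,4-diketone in one operation. The two α-centres are then set against thermodynamics by kinetic protonation of the dienediolate, and hydrogenolysis frees the six phenols.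

Key step: step 11

Assumption: L* is the binaphthol-derived N,N-bis(1-phenylethyl)phosphoramidite, used in the enantiomeric form that gives the (S)-configured branched product with oxygen nucleophiles; compound 17 is drawn as its expected main isomer.

**Step 1**
Reactants: 1 4-(benzyloxy)benzaldehyde; 2 triethyl phosphonoacetate
Product: 3 ethyl (E)-3-[4-(benzyloxy)phenyl]prop-2-enoate
Conditions: NaH, THF, 0 °C to rt
Reagents that add atoms: none
Why: Horner–Wadsworth–Emmons olefination of an aromatic aldehyde with a stabilized phosphonate anion should give the (E)-cinnamate.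

**Step 2**
Reactants: 3 ethyl (E)-3-[4-(benzyloxy)phenyl]prop-2-enoate
Product: 4 (E)-3-[4-(benzyloxy)phenyl]prop-2-en-1-ol
Conditions: i-Bu2AlH, CH2Cl2, −78 °C
Reagents that add atoms: none
Why: 1,2-reduction of the conjugated ester with an aluminium hydride at low temperature should give the allylic alcohol and leave the alkene and the benzyl ether intact (ester reduction).

**Step 3**
Reactants: 4 (E)-3-[4-(benzyloxy)phenyl]prop-2-en-1-ol
Product: 5 (E)-3-[4-(benzyloxy)phenyl]prop-2-en-1-yl methyl carbonate
Conditions: ClCO2Me, pyridine, CH2Cl2, 0 °C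
Reagents that add atoms: methyl chloroformate, COC(=O)Cl
Why: Acylation of the primary alcohol with a chloroformate gives the linear allylic carbonate, the usual precursor of an iridium π-allyl complex (carbonate formation).

**Step 4**
Reactants: 5 (E)-3-[4-(benzyloxy)phenyl]prop-2-en-1-yl methyl carbonate
Product: 6 (S)-1-[4-(benzyloxy)phenyl]prop-2-en-1-ol
Conditions: [Ir(cod)Cl]2, phosphoramidite L*, n-PrNH2, KHCO3, THF/H2O, rt
Reagents that add atoms: potassium hydrogen carbonate, [K+].OC([O-])=O (delivers the hydroxyl oxygen)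
Why: Iridium-catalysed asymmetric allylic substitution with hydrogen carbonate as a hydroxide equivalent is branched-selective, and the phosphoramidite ligand fixes the face of the π-allyl complex that is attacked, which should set the (S)-carbinol centre (allylic hydroxylation).

**Step 5**
Reactants: 5 (E)-3-[4-(benzyloxy)phenyl]prop-2-en-1-yl methyl carbonate; 6 (S)-1-[4-(benzyloxy)phenyl]prop-2-en-1-ol
Product: 7 bis{(1S)-1-[4-(benzyloxy)phenyl]prop-2-en-1-yl} ether
Conditions: [Ir(cod)Cl]2, phosphoramidite L*, n-PrNH2, K3PO4, THF, rt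
Reagents that add atoms: none
Why: Iridium-catalysed asymmetric allylic etherification: the alkoxide of 6 attacks the aryl-substituted terminus of the same π-allyl complex under control of the same ligand enantiomer, which should set the second (S) centre while the centre of 6 is not involved, so the C2-symmetric (S,S)-ether results.

**Step 6**
Reactants: 7 bis{(1S)-1-[4-(benzyloxy)phenyl]prop-2-en-1-yl} ether
Product: 9 (3S,3'S)-3,3'-oxybis{3-[4-(benzyloxy)phenyl]propan-1-ol}, via bis(9-borabicyclononyl) adduct 8 (not isolated)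
Conditions: 9-BBN-H (2.5 equiv), THF, 0 °C to rt; then NaOH, H2O2, 0 °C
Reagents that add atoms: 9-borabicyclo[3.3.1]nonane, [H]B1C2CCCC1CCC2 (boron fragment of intermediate 8, one per alkene); hydrogen peroxide, OO (hydroxyl oxygen)
Why: Anti-Markovnikov hydroboration of both terminal alkenes with a hindered dialkylborane and oxidation with retention should give the primary alcohols without touching the two ether stereocentres (hydroboration–oxidation).

**Step 7**
Reactants: 9 (3S,3'S)-3,3'-oxybis{3-[4-(benzyloxy)phenyl]propan-1-ol}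
Product: 10 (3S,3'S)-3,3'-oxybis{3-[4-(benzyloxy)phenyl]propanal}
Conditions: Dess–Martin periodinane (2.5 equiv), NaHCO3, CH2Cl2, 0 °C to rt
Reagents that add atoms: none
Why: Dess–Martin oxidation converts the primary alcohols into aldehydes under buffered non-basic conditions, which avoids β-elimination of the ether oxygen.

**Step 8**
Reactants: 11 4-bromobenzene-1,3-diol
Product: 12 2,4-bis(benzyloxy)-1-bromobenzene
Conditions: BnBr (2.2 equiv), K2CO3, DMF, 60 °C
Reagents that add atoms: benzyl bromide, BrCc1ccccc1 (two equivalents, one per hydroxyl group)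
Why: Williamson ether synthesis on both phenolic hydroxyl groups with a benzylic halide and a carbonate base.

**Step 9**
Reactants: 10 (3S,3'S)-3,3'-oxybis{3-[4-(benzyloxy)phenyl]propanal}; 12 2,4-bis(benzyloxy)-1-bromobenzene (2.4 equiv in total, one aryl unit for each of the two aldehyde groups)
Product: 14 (3S,3'S)-3,3'-oxybis{1-[2,4-bis(benzyloxy)phenyl]-3-[4-(benzyloxy)phenyl]propan-1-ol}, via aryl Grignard reagent 13 (not isolated)
Conditions: 12 (2.4 equiv), Mg, LiCl, THF, rt; then 10 (1 equiv), −78 to 0 °C; NH4Cl (aq)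
Reagents that add atoms: 2,4-bis(benzyloxy)-1-bromobenzene, Brc1ccc(OCc2ccccc2)cc1OCc1ccccc1 (the second equivalent of 12, which supplies the aryl group of the second carbinol); magnesium, [Mg] (metal of intermediate 13)
Why: Twofold Grignard addition: one molecule of the aryl nucleophile 13 adds to each of the two aldehyde groups at low temperature, which should outrun enolization and β-elimination, and the two new carbinol centres, formed without control, are removed in step 10.

**Step 10**
Reactants: 14 (3S,3'S)-3,3'-oxybis{1-[2,4-bis(benzyloxy)phenyl]-3-[4-(benzyloxy)phenyl]propan-1-ol}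
Product: 15 (3S,3'S)-3,3'-oxybis{1-[2,4-bis(benzyloxy)phenyl]-3-[4-(benzyloxy)phenyl]propan-1-one}
Conditions: Dess–Martin periodinane (2.5 equiv), NaHCO3, CH2Cl2, rt
Reagents that add atoms: none
Why: Dess–Martin oxidation of the secondary benzylic alcohols gives the aryl ketones without acid or base that could ionize the bis-benzylic ether.

**Step 11**
Reactants: 15 (3S,3'S)-3,3'-oxybis{1-[2,4-bis(benzyloxy)phenyl]-3-[4-(benzyloxy)phenyl]propan-1-one}
Product: 17 [(2S,3S,4S,5S)-2,5-bis[4-(benzyloxy)phenyl]oxolane-3,4-diyl]bis{[2,4-bis(benzyloxy)phenyl]methanone}, via dilithium bis-enolate 16 (not isolated)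
Conditions: LiN(i-Pr)2 (2.5 equiv), THF, −78 °C, slow addition of 15 at 0.02 M; then CuCl2 (2.5 equiv), DMF, −78 to −40 °C
Reagents that add atoms: lithium diisopropylamide, [Li+].CC(C)[N-]C(C)C (lithium of intermediate 16)
Why: Slow addition of 15 to excess amide base should enolize both ketones to the bis-(Z)-enolate 16 before a mono-enolate can undergo aldol closure or β-elimination; CuCl2 then oxidizes one enolate to an α-keto radical (or its divalent-copper enolate), which attacks the second enolate carbon and is oxidized again, so two one-electron transfers turn two C–H bonds into the C3–C4 bond. The closest known reaction is the copper-mediated oxidative coupling of ketone enolates to 1,4-diketones in its intramolecular form (oxidative enolate coupling). The oxolane closes in the 5-exo-trig mode, the radical at C3 adding to the exocyclic enolate double bond at C4. C3 and C4 become stereocentres: allylic 1,3-strain in each enolate turns the C2 or C5 aryl group away from the forming bond, so the all-trans isomer 17 should dominate, but these two centres are provisional because step 12 passes all C3/C4 isomers through one dienediolate, while C2 and C5 are not touched. The step needs C–C coupling inside the molecule to win over loss of the β-ether oxygen and over intermolecular coupling; the 1,5-relationship of the two enolate carbons through O1, the low temperature and the dilution should secure this.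

**Step 12**
Reactants: 17 [(2S,3S,4S,5S)-2,5-bis[4-(benzyloxy)phenyl]oxolane-3,4-diyl]bis{[2,4-bis(benzyloxy)phenyl]methanone}
Product: 19 [(2S,3R,4R,5S)-2,5-bis[4-(benzyloxy)phenyl]oxolane-3,4-diyl]bis{[2,4-bis(benzyloxy)phenyl]methanone}, via dilithium dienediolate 18 (not isolated)
Conditions: LiN(i-Pr)2 (3 equiv), THF/DMPU, −78 to −20 °C; then cannulation into AcOH/THF, −78 °C
Reagents that add atoms: lithium diisopropylamide, [Li+].CC(C)[N-]C(C)C (lithium of intermediate 18)
Why: Kinetic diastereoselective protonation of an enolate: in the C2-symmetric dienediolate 18 the O–Li groups lie inside and the enolate aryl groups outside, allylic 1,3-strain holds the C2 and C5 aryl groups pseudo-axial on opposite faces, and each proton should therefore enter C3 and C4 anti to the neighbouring aryl group, which places each aroyl group cis to its neighbouring aryl group and the two aroyl groups trans to each other, while the cold acidic quench prevents equilibration to the all-trans isomer.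

**Step 13**
Reactants: 19 [(2S,3R,4R,5S)-2,5-bis[4-(benzyloxy)phenyl]oxolane-3,4-diyl]bis{[2,4-bis(benzyloxy)phenyl]methanone}
Product: 20 [(2S,3R,4R,5S)-2,5-bis(4-hydroxyphenyl)oxolane-3,4-diyl]bis[(2,4-dihydroxyphenyl)methanone]
Conditions: H2 (1 atm), Pd/C, EtOAc/THF, rt
Reagents that add atoms: none
Why: Hydrogenolysis of the six aryl benzyl ethers over palladium runs under neutral conditions, so the base-sensitive C3 and C4 centres should not epimerize, and aryl benzyl ethers are cleaved faster than the cyclic dialkyl benzylic C–O bonds and the aryl ketones.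

**Compound list**

1 | 4-(benzyloxy)benzaldehyde | O=Cc1ccc(OCc2ccccc2)cc1 | starting material
2 | triethyl phosphonoacetate | CCOC(=O)CP(=O)(OCC)OCC | starting material
3 | ethyl (E)-3-[4-(benzyloxy)phenyl]prop-2-enoate | CCOC(=O)/C=C/c1ccc(OCc2ccccc2)cc1 | intermediate
4 | (E)-3-[4-(benzyloxy)phenyl]prop-2-en-1-ol | OC/C=C/c1ccc(OCc2ccccc2)cc1 | intermediate
5 | (E)-3-[4-(benzyloxy)phenyl]prop-2-en-1-yl methyl carbonate | COC(=O)OC/C=C/c1ccc(OCc2ccccc2)cc1 | intermediate
6 | (S)-1-[4-(benzyloxy)phenyl]prop-2-en-1-ol | C=C[C@H](O)c1ccc(OCc2ccccc2)cc1 | intermediate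
7 | bis{(1S)-1-[4-(benzyloxy)phenyl]prop-2-en-1-yl} ether | C=C[C@H](O[C@@H](C=C)c1ccc(OCc2ccccc2)cc1)c1ccc(OCc2ccccc2)cc1 | intermediate
8 | 9,9'-{oxybis[(3S)-3-[4-(benzyloxy)phenyl]propane-3,1-diyl]}bis(9-borabicyclo[3.3.1]nonane) | C1CCC2CCCC1B2CC[C@H](O[C@@H](CCB1C2CCCC1CCC2)c1ccc(OCc2ccccc2)cc1)c1ccc(OCc2ccccc2)cc1 | intermediate (not isolated)
9 | (3S,3'S)-3,3'-oxybis{3-[4-(benzyloxy)phenyl]propan-1-ol} | OCC[C@H](O[C@@H](CCO)c1ccc(OCc2ccccc2)cc1)c1ccc(OCc2ccccc2)cc1 | intermediate
10 | (3S,3'S)-3,3'-oxybis{3-[4-(benzyloxy)phenyl]propanal} | O=CC[C@H](O[C@@H](CC=O)c1ccc(OCc2ccccc2)cc1)c1ccc(OCc2ccccc2)cc1 | intermediate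
11 | 4-bromobenzene-1,3-diol | Oc1ccc(Br)c(O)c1 | starting material
12 | 2,4-bis(benzyloxy)-1-bromobenzene | Brc1ccc(OCc2ccccc2)cc1OCc1ccccc1 | intermediate
13 | [2,4-bis(benzyloxy)phenyl]magnesium bromide | Br[Mg]c1ccc(OCc2ccccc2)cc1OCc1ccccc1 | intermediate (not isolated)
14 | (3S,3'S)-3,3'-oxybis{1-[2,4-bis(benzyloxy)phenyl]-3-[4-(benzyloxy)phenyl]propan-1-ol}, mixture of epimers at the two carbinol carbons | OC(C[C@H](O[C@@H](CC(O)c1ccc(OCc2ccccc2)cc1OCc1ccccc1)c1ccc(OCc2ccccc2)cc1)c1ccc(OCc2ccccc2)cc1)c1ccc(OCc2ccccc2)cc1OCc1ccccc1 | intermediate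
15 | (3S,3'S)-3,3'-oxybis{1-[2,4-bis(benzyloxy)phenyl]-3-[4-(benzyloxy)phenyl]propan-1-one} | O=C(C[C@H](O[C@@H](CC(=O)c1ccc(OCc2ccccc2)cc1OCc1ccccc1)c1ccc(OCc2ccccc2)cc1)c1ccc(OCc2ccccc2)cc1)c1ccc(OCc2ccccc2)cc1OCc1ccccc1 | intermediate
16 | dilithium (1Z,1'Z,3S,3'S)-3,3'-oxybis{1-[2,4-bis(benzyloxy)phenyl]-3-[4-(benzyloxy)phenyl]prop-1-en-1-olate} | [Li+].[Li+].[O-]/C(=C\[C@H](O[C@@H](/C=C(\[O-])c1ccc(OCc2ccccc2)cc1OCc1ccccc1)c1ccc(OCc2ccccc2)cc1)c1ccc(OCc2ccccc2)cc1)c1ccc(OCc2ccccc2)cc1OCc1ccccc1 | intermediate (not isolated)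
17 | [(2S,3S,4S,5S)-2,5-bis[4-(benzyloxy)phenyl]oxolane-3,4-diyl]bis{[2,4-bis(benzyloxy)phenyl]methanone}, all-trans, expected main isomer; C3/C4 epimers are carried along | O=C(c1ccc(OCc2ccccc2)cc1OCc1ccccc1)[C@H]1[C@H](C(=O)c2ccc(OCc3ccccc3)cc2OCc2ccccc2)[C@@H](c2ccc(OCc3ccccc3)cc2)O[C@@H]1c1ccc(OCc2ccccc2)cc1 | intermediate
18 | dilithium (E,E)-{(2R,5R)-2,5-bis[4-(benzyloxy)phenyl]oxolane-3,4-diylidene}bis{[2,4-bis(benzyloxy)phenyl]methanolate}; same spatial arrangement at C2/C5 as 17, the descriptors change with the CIP priorities | [Li+].[Li+].[O-]/C(c1ccc(OCc2ccccc2)cc1OCc1ccccc1)=C1\C(=C(/[O-])c2ccc(OCc3ccccc3)cc2OCc2ccccc2)[C@@H](c2ccc(OCc3ccccc3)cc2)O[C@@H]1c1ccc(OCc2ccccc2)cc1 | intermediate (not isolated)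
19 | [(2S,3R,4R,5S)-2,5-bis[4-(benzyloxy)phenyl]oxolane-3,4-diyl]bis{[2,4-bis(benzyloxy)phenyl]methanone} | O=C(c1ccc(OCc2ccccc2)cc1OCc1ccccc1)[C@@H]1[C@@H](C(=O)c2ccc(OCc3ccccc3)cc2OCc2ccccc2)[C@@H](c2ccc(OCc3ccccc3)cc2)O[C@@H]1c1ccc(OCc2ccccc2)cc1 | intermediate
20 | [(2S,3R,4R,5S)-2,5-bis(4-hydroxyphenyl)oxolane-3,4-diyl]bis[(2,4-dihydroxyphenyl)methanone] | O=C(c1ccc(O)cc1O)[C@@H]1[C@@H](C(=O)c2ccc(O)cc2O)[C@@H](c2ccc(O)cc2)O[C@@H]1c1ccc(O)cc1 | target

**Count and risks**

Total steps: 13. Longest linear sequence: 12 steps (steps 1–7 and 9–13).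

Step 12 is the most likely to fail. The second protonation may lack facial selectivity, because the C4 enolate is flanked by the new C3 aroyl group as well as by the C5 aryl group, and the product may equilibrate towards the all-trans isomer during the quench. The fallback sets out from 17. Compound 17 is deprotonated twice as in step 12 and the dienediolate is oxidized with I2 at −78 °C to [(2R,5R)-2,5-bis[4-(benzyloxy)phenyl]-2,5-dihydrofuran-3,4-diyl]bis{[2,4-bis(benzyloxy)phenyl]methanone} F1. This ene-dione is reduced with Zn dust in AcOH at 0 °C (dissolving-metal reduction of an ene-dione). The neutral bis-enol is then formed and ketonized in a protic medium, each enol being protonated from the face away from its neighbouring aryl group. The fallback returns to the route at 19.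

Step 11 is the second risk. The lithium enolate may lose the β-ether oxygen (E1cB) to give a chalcone, a mono-enolate may close by aldol addition, or the product may be oxidized further. The fallback sets out from 15. The diketone is trapped by in situ quench (Me3SiCl, LiN(SiMe3)2, THF, −78 °C) as the (Z,Z)-bis(trimethylsilyl enol ether) of 15 F2, so that no free enolate accumulates. Ag2O in DMSO then couples the two enol ether carbons (silver oxide-mediated oxidative coupling of silyl enol ethers to 1,4-diketones). The fallback returns at 17.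

Step 5 is the third risk. Attack of the hindered secondary alkoxide may be slow, and the branched selectivity or the configuration of the new centre may erode through ionization of the electron-rich allyl ether. The fallback sets out from 6. Part of 6 is converted with ClCO2Me and pyridine into (S)-1-[4-(benzyloxy)phenyl]prop-2-en-1-yl methyl carbonate F3. F3 is coupled with the lithium alkoxide of 6 under [Ir(cod)Cl]2 and P(OPh)3, a system in which enantioenriched branched allylic carbonates are substituted with net retention. The configuration of the new centre then comes from the substrate and not from a chiral ligand. The fallback returns at 7.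

**Further compounds**

F1 | step 12 | [(2R,5R)-2,5-bis[4-(benzyloxy)phenyl]-2,5-dihydrofuran-3,4-diyl]bis{[2,4-bis(benzyloxy)phenyl]methanone} | O=C(c1ccc(OCc2ccccc2)cc1OCc1ccccc1)C1=C(C(=O)c2ccc(OCc3ccccc3)cc2OCc2ccccc2)[C@@H](c2ccc(OCc3ccccc3)cc2)O[C@@H]1c1ccc(OCc2ccccc2)cc1
F2 | step 11 | (1Z,1'Z,3S,3'S)-3,3'-oxybis{1-[2,4-bis(benzyloxy)phenyl]-3-[4-(benzyloxy)phenyl]-1-(trimethylsilyloxy)prop-1-ene} | C[Si](C)(C)O/C(=C\[C@H](O[C@@H](/C=C(\O[Si](C)(C)C)c1ccc(OCc2ccccc2)cc1OCc1ccccc1)c1ccc(OCc2ccccc2)cc1)c1ccc(OCc2ccccc2)cc1)c1ccc(OCc2ccccc2)cc1OCc1ccccc1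
F3 | step 5 | (S)-1-[4-(benzyloxy)phenyl]prop-2-en-1-yl methyl carbonate | COC(=O)O[C@@H](C=C)c1ccc(OCc2ccccc2)cc1
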